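**Strategy.** The decalin is cut across ring B at C6–C7 and C5–C10 (drimane numbering), which unravels both rings to an open-chain (Z)-configured 2-(trimethylsilylmethyl)-1,3-diene carrying a tethered (E)-enal. One intramolecular Diels–Alder reaction closes ring A through the tether and ring B by cycloaddition. It exploits the cis ring fusion (H-5 syn to CH3-10) and the C8/C9 substitution of ring B: the Z-diene can only give the cis-decalin, the C3 bromide stereocentre (set by organocatalytic α-bromination) steers the facial sense, and the allylsilane left at C8=C9 is later protonated to the exocyclic methylene and H-9. The formyl activator at C6 is removed by decarbonylation.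

Key step: step 13

Remark 1: drimane numbering is used for the skeleton (ring carbons C1 to C10, C11 = ArCH2, C12 = exocyclic CH2); β is the face of the C10 methyl group. The target SMILES is read as the cis-fused decalin with Br-3, H-5, H-9 and CH3-10 all β (3S,5S,9R,10R).
Remark 2: Ar* = 2,5-bis(tert-butyldimethylsilyloxy)-4-(1,3-dioxolan-2-yl)phenyl.

**Bromide fragment**

Step 1
Reactants: 1 methyl 3,3-dimethylpent-4-enoate; 2 triethyl(prop-2-en-1-yloxy)silane
Product: 3 methyl (4E)-3,3-dimethyl-6-(triethylsilyloxy)hex-4-enoate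
Conditions: second-generation Hoveyda–Grubbs catalyst (5 mol%), 2 (3 equiv), CH2Cl2, 40 °C
Reagents that add atoms: none
Why: Olefin cross-metathesis of the hindered vinyl group on the quaternary carbon with an excess of the unhindered allyl ether should give the E-alkene selectively, since the bulky quaternary substituent disfavours the Z-metallacycle.

Step 2
Reactants: 3 methyl (4E)-3,3-dimethyl-6-(triethylsilyloxy)hex-4-enoate
Product: 4 (4E)-3,3-dimethyl-6-(triethylsilyloxy)hex-4-enal
Conditions: i-Bu2AlH (1.05 equiv), CH2Cl2, −78 °C; aq. potassium sodium tartrate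
Reagents that add atoms: none
Why: Partial hydride reduction of the ester stops at the tetrahedral aluminate at −78 °C and releases the aldehyde on work-up.

Step 3
Reactants: 4 (4E)-3,3-dimethyl-6-(triethylsilyloxy)hex-4-enal
Product: 6 (2R,4E)-2-bromo-3,3-dimethyl-6-(triethylsilyloxy)hex-4-en-1-ol, via α-bromo aldehyde 5 (not isolated)
Conditions: (R)-2-{bis[3,5-bis(trifluoromethyl)phenyl](trimethylsilyloxy)methyl}pyrrolidine (10 mol%), PhCO2H (10 mol%), 4,4-dibromo-2,6-di-tert-butylcyclohexa-2,5-dien-1-one (1.05 equiv), H2O (2 equiv), CH2Cl2/pentane, −40 °C; then NaBH4, MeOH, 0 °C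
Reagents that add atoms: 4,4-dibromo-2,6-di-tert-butylcyclohexa-2,5-dien-1-one (CC(C)(C)C1=CC(Br)(Br)C=C(C(C)(C)C)C1=O)
Why: Enamine-catalysed α-bromination: the diarylsilyloxymethyl group shields one face of the (E)-anti-enamine, so the (R)-catalyst should deliver bromine to give the 2R centre (the future C3); the adjacent quaternary carbon slows racemisation and the aldehyde is reduced in the same flask.

Step 4
Reactants: 6 (2R,4E)-2-bromo-3,3-dimethyl-6-(triethylsilyloxy)hex-4-en-1-ol
Product: 7 (2R,4E)-2-bromo-3,3-dimethyl-6-(triethylsilyloxy)hex-4-en-1-yl trifluoromethanesulfonate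
Conditions: Tf2O, 2,6-lutidine, CH2Cl2, −78 °C; used crude
Reagents that add atoms: trifluoromethanesulfonic anhydride (O=S(=O)(OS(=O)(=O)C(F)(F)F)C(F)(F)F)
Why: O-Sulfonylation of the primary alcohol gives a 2-bromoalkyl triflate (the class of 2-bromoethyl triflate) without touching the bromide-bearing stereocentre.

**Aryl fragment**

Step 5
Reactants: 8 2,5-dihydroxybenzene-1,4-dicarbaldehyde
Product: 9 2,5-bis(tert-butyldimethylsilyloxy)benzene-1,4-dicarbaldehyde
Conditions: t-BuMe2SiCl, imidazole, DMF, 23 °C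
Reagents that add atoms: tert-butyldimethylsilyl chloride (CC(C)(C)[Si](C)(C)Cl)
Why: Standard silylation of both phenols; aryl silyl ethers are chosen because they can be removed at the end without acid.

Step 6
Reactants: 9 2,5-bis(tert-butyldimethylsilyloxy)benzene-1,4-dicarbaldehyde
Product: 10 2,5-bis(tert-butyldimethylsilyloxy)-4-(hydroxymethyl)benzaldehyde
Conditions: NaBH4 (0.3 equiv), THF/EtOH, −20 °C
Reagents that add atoms: none
Why: Chemoselective monoreduction: once one formyl group is reduced the remaining aldehyde loses its para acceptor and is less electrophilic, so the second reduction should be slower; unreacted 9 is recycled.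

Step 7
Reactants: 10 2,5-bis(tert-butyldimethylsilyloxy)-4-(hydroxymethyl)benzaldehyde
Product: 11 [2,5-bis(tert-butyldimethylsilyloxy)-4-(1,3-dioxolan-2-yl)phenyl]methanol
Conditions: HOCH2CH2OH (5 equiv), pyridinium p-toluenesulfonate (10 mol%), benzene, reflux, Dean–Stark trap
Reagents that add atoms: ethylene glycol (OCCO)
Why: Acid-catalysed acetalisation masks the aryl aldehyde against the organometallic and rhodium steps; aryl silyl ethers tolerate the weak pyridinium acid.

Step 8
Reactants: 11 [2,5-bis(tert-butyldimethylsilyloxy)-4-(1,3-dioxolan-2-yl)phenyl]methanol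
Product: 12 2-[4-(bromomethyl)-2,5-bis(tert-butyldimethylsilyloxy)phenyl]-1,3-dioxolane (Ar*CH2Br)
Conditions: CBr4, PPh3, 2,6-lutidine (0.3 equiv), CH2Cl2, 0 °C
Reagents that add atoms: carbon tetrabromide (BrC(Br)(Br)Br)
Why: Appel bromination of the benzylic alcohol under buffered, neutral conditions that spare the acetal.

**Union and endgame**

Step 9
Reactants: 13 methyl acetoacetate; 7 (2R,4E)-2-bromo-3,3-dimethyl-6-(triethylsilyloxy)hex-4-en-1-yl trifluoromethanesulfonate; 12 Ar*CH2Br
Product: 16 methyl (6S,8E)-2-(Ar*-methyl)-6-bromo-7,7-dimethyl-3-oxo-10-(triethylsilyloxy)dec-8-enoate (both C2 epimers), via acetoacetate dianion 14 (not isolated), via keto ester enolate 15 (not isolated)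
Conditions: 13, NaH (1.05 equiv), THF, 0 °C; n-BuLi (1.0 equiv), 0 °C; 7 (0.95 equiv), −78 to −20 °C; then 12 (0.95 equiv), DMPU, 0 to 23 °C
Reagents that add atoms: none
Why: Weiler dianion alkylation: the γ-carbanion displaces the primary triflate by SN2 (the neopentylic secondary bromide is inert and C3 is not involved, its descriptor changing to S only by priority), and the remaining α-enolate is then C-benzylated; the new α-centre forms unselectively and is erased in step 10.

Step 10
Reactants: 16 methyl (6S,8E)-2-(Ar*-methyl)-6-bromo-7,7-dimethyl-3-oxo-10-(triethylsilyloxy)dec-8-enoate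
Product: 17 methyl (2E,6S,8E)-2-(Ar*-methyl)-6-bromo-7,7-dimethyl-3-(4-methylbenzenesulfonyloxy)-10-(triethylsilyloxy)deca-2,8-dienoate
Conditions: TsCl, N-methylimidazole, Et3N, CH2Cl2, −15 to 23 °C
Reagents that add atoms: p-toluenesulfonyl chloride (Cc1ccc(S(=O)(=O)Cl)cc1)
Why: Stereoselective enol sulfonylation of an α-substituted β-keto ester: without a chelating metal the enolate oxygen lies anti to the ester carbonyl and should be tosylated as the (E)-isomer (OTs trans to CO2Me), whereas LiCl/TMEDA conditions would give Z.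

Step 11
Reactants: 17 methyl (2E,6S,8E)-2-(Ar*-methyl)-6-bromo-7,7-dimethyl-3-(4-methylbenzenesulfonyloxy)-10-(triethylsilyloxy)deca-2,8-dienoate
Product: 18 methyl (2Z,6S,8E)-2-(Ar*-methyl)-6-bromo-3,7,7-trimethyl-10-(triethylsilyloxy)deca-2,8-dienoate
Conditions: MeZnCl (2 equiv), Pd(dppf)Cl2 (5 mol%), THF, 50 °C
Reagents that add atoms: methylzinc chloride (C[Zn]Cl)
Why: Negishi coupling of the activated enol tosylate proceeds with retention, so CH3 takes the place of OTs and the C1 chain stays cis to the ester (the future Z-diene); the hindered secondary alkyl bromide should not undergo oxidative addition with this catalyst.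

Step 12
Reactants: 18 methyl (2Z,6S,8E)-2-(Ar*-methyl)-6-bromo-3,7,7-trimethyl-10-(triethylsilyloxy)deca-2,8-dienoate
Product: 20 triethyl{[(2E,5S,8Z)-9-(Ar*-methyl)-5-bromo-4,4,8-trimethyl-10-[(trimethylsilyl)methyl]undeca-2,8,10-trien-1-yl]oxy}silane, via bis(silylmethyl) carbinol 19 (not isolated)
Conditions: Me3SiCH2MgCl (5 equiv), CeCl3 (5 equiv), THF, −78 to 23 °C; then SiO2, CH2Cl2, 23 °C
Reagents that add atoms: (trimethylsilyl)methylmagnesium chloride (C[Si](C)(C)C[Mg]Cl)
Why: Bunnelle allylsilane synthesis: double addition of the non-basic organocerium reagent to the ester and silica-induced Peterson elimination of the β-hydroxysilane give the 2-(trimethylsilylmethyl)-1,3-diene without touching the tetrasubstituted alkene geometry.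

Step 13
Reactants: 20 triethyl{[(2E,5S,8Z)-9-(Ar*-methyl)-5-bromo-4,4,8-trimethyl-10-[(trimethylsilyl)methyl]undeca-2,8,10-trien-1-yl]oxy}silane
Product: 22 (3S,5S,6R,10S)-9-(Ar*-methyl)-3-bromo-4,4,10-trimethyl-8-[(trimethylsilyl)methyl]-cis-octal-8-ene-6-carbaldehyde (drimane numbering; Br-3, H-5, CHO-6 and CH3-10 all β), via trienal 21 (not isolated)
Conditions: IBX (3 equiv), DMSO, 23 °C; aqueous work-up; crude 21 in PhMe (0.01 M), BHT, 110 °C
Reagents that add atoms: none
Why: IBX first cleaves and oxidises the allylic triethylsilyl ether to the (E)-enal (aryl silyl ethers and the dioxolane are left), whose LUMO then engages the electron-rich 2-(silylmethyl)diene in a concerted, asynchronous, normal-demand intramolecular Diels–Alder reaction; the closest precedents are type 1 cycloadditions of (Z)-diene 1,3,9-decatrienes bearing carbonyl-activated dienophiles, which give cis-fused octalins. Ring A closes as a six-membered ring through the C1–C4 tether in a chair-like array as C5–C10 forms, and ring B is the new cyclohexene, formed suprafacially on both components through a boat-like [4+2] transition state. At C10 and C5 the tether sits on the inner (Z) position of the diene terminus, so only the tether-exo mode is geometrically possible and H-5 ends syn to CH3-10 (cis fusion); at C6 the E-enal places the formyl group trans to C4 (this centre is erased in step 14). The absolute sense at C5 and C10 is relayed from C3: the chair tether with equatorial bromine should be used, because the alternative places bromine 1,3-diaxial to the incoming C6. The step needs cis over trans fusion, which the stereodefined Z-diene from steps 10 and 11 secures, and cycloaddition faster than the [1,5]-hydrogen shift open to Z-dienes, which the formyl activation and the gem-dimethyl group at C4 should secure by letting the reaction run near 110 °C.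

Step 14
Reactants: 22 (3S,5S,6R,10S)-9-(Ar*-methyl)-3-bromo-4,4,10-trimethyl-8-[(trimethylsilyl)methyl]-cis-octal-8-ene-6-carbaldehyde
Product: 23 (3S,5S,10S)-9-(Ar*-methyl)-3-bromo-4,4,10-trimethyl-8-[(trimethylsilyl)methyl]-cis-octal-8-ene (drimane numbering; Br-3, H-5 and CH3-10 all β)
Conditions: RhCl(PPh3)3 (1.2 equiv), PhCN, 130 °C
Reagents that add atoms: none
Why: Tsuji–Wilkinson decarbonylation (formyl C–H oxidative addition, CO extrusion, reductive elimination) removes the activating group and leaves C6 as CH2; the acetal keeps the aryl aldehyde out of the reaction, and the tetrasubstituted alkene and the hindered bromide should be inert to the rhodium complex.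

Step 15
Reactants: 23 (3S,5S,10S)-9-(Ar*-methyl)-3-bromo-4,4,10-trimethyl-8-[(trimethylsilyl)methyl]-cis-octal-8-ene
Product: 25 4-{[(1R,4aS,6S,8aR)-6-bromo-5,5,8a-trimethyl-2-methylidenedecahydronaphthalen-1-yl]methyl}-2,5-bis(tert-butyldimethylsilyloxy)benzaldehyde, via dioxolane-protected exocyclic alkene 24 (not isolated)
Conditions: CF3CO2H (5 equiv), CH2Cl2, −20 °C; then H2O/THF, 0 °C
Reagents that add atoms: water (O)
Why: Protodesilylation of the allylsilane (anti SE2′): the proton should add to C9 axially on the convex β face of the cis-octalin (the α face is covered by ring A, C1 being axial on ring B), giving H-9 β with the arylmethyl group equatorial as the β-silyl cation at C8 collapses to the exocyclic alkene; water then hydrolyses the dioxolane while the aryl silyl ethers survive.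

Step 16
Reactants: 25 4-{[(1R,4aS,6S,8aR)-6-bromo-5,5,8a-trimethyl-2-methylidenedecahydronaphthalen-1-yl]methyl}-2,5-bis(tert-butyldimethylsilyloxy)benzaldehyde
Product: 26 4-{[(1R,4aS,6S,8aR)-6-bromo-5,5,8a-trimethyl-2-methylidenedecahydronaphthalen-1-yl]methyl}-2,5-dihydroxybenzaldehyde
Conditions: Bu4NF (2.5 equiv), AcOH (3 equiv), THF, 0 °C, under argon
Reagents that add atoms: none
Why: Buffered fluoride cleavage of the two aryl silyl ethers is non-acidic, so the exocyclic alkene should neither isomerise nor be trapped by the ortho-phenol as a chroman.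

**Compound list**

1 | methyl 3,3-dimethylpent-4-enoate | COC(=O)CC(C)(C)C=C | starting material
2 | triethyl(prop-2-en-1-yloxy)silane | C=CCO[Si](CC)(CC)CC | starting material
3 | methyl (4E)-3,3-dimethyl-6-(triethylsilyloxy)hex-4-enoate | COC(=O)CC(C)(C)/C=C/CO[Si](CC)(CC)CC | intermediate
4 | (4E)-3,3-dimethyl-6-(triethylsilyloxy)hex-4-enal | O=CCC(C)(C)/C=C/CO[Si](CC)(CC)CC | intermediate
5 | (2R,4E)-2-bromo-3,3-dimethyl-6-(triethylsilyloxy)hex-4-enal (not isolated) | O=C[C@H](Br)C(C)(C)/C=C/CO[Si](CC)(CC)CC | intermediate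
6 | (2R,4E)-2-bromo-3,3-dimethyl-6-(triethylsilyloxy)hex-4-en-1-ol | OC[C@H](Br)C(C)(C)/C=C/CO[Si](CC)(CC)CC | intermediate
7 | (2R,4E)-2-bromo-3,3-dimethyl-6-(triethylsilyloxy)hex-4-en-1-yl trifluoromethanesulfonate | FC(F)(F)S(=O)(=O)OC[C@H](Br)C(C)(C)/C=C/CO[Si](CC)(CC)CC | intermediate
8 | 2,5-dihydroxybenzene-1,4-dicarbaldehyde | O=Cc1cc(O)c(C=O)cc1O | starting material
9 | 2,5-bis(tert-butyldimethylsilyloxy)benzene-1,4-dicarbaldehyde | O=Cc1cc(O[Si](C)(C)C(C)(C)C)c(C=O)cc1O[Si](C)(C)C(C)(C)C | intermediate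
10 | 2,5-bis(tert-butyldimethylsilyloxy)-4-(hydroxymethyl)benzaldehyde | OCc1cc(O[Si](C)(C)C(C)(C)C)c(C=O)cc1O[Si](C)(C)C(C)(C)C | intermediate
11 | [2,5-bis(tert-butyldimethylsilyloxy)-4-(1,3-dioxolan-2-yl)phenyl]methanol | OCc1cc(O[Si](C)(C)C(C)(C)C)c(C2OCCO2)cc1O[Si](C)(C)C(C)(C)C | intermediate
12 | 2-[4-(bromomethyl)-2,5-bis(tert-butyldimethylsilyloxy)phenyl]-1,3-dioxolane | BrCc1cc(O[Si](C)(C)C(C)(C)C)c(C2OCCO2)cc1O[Si](C)(C)C(C)(C)C | intermediate
13 | methyl acetoacetate | COC(=O)CC(C)=O | starting material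
14 | sodium lithium dianion of methyl acetoacetate (not isolated) | C=C([O-])C=C([O-])OC.[Na+].[Li+] | intermediate
15 | sodium enolate of methyl (6S,8E)-6-bromo-7,7-dimethyl-3-oxo-10-(triethylsilyloxy)dec-8-enoate (not isolated) | COC(=O)C=C([O-])CC[C@H](Br)C(C)(C)/C=C/CO[Si](CC)(CC)CC.[Na+] | intermediate
16 | methyl (6S,8E)-2-(Ar*-methyl)-6-bromo-7,7-dimethyl-3-oxo-10-(triethylsilyloxy)dec-8-enoate, both C2 epimers | COC(=O)C(Cc1cc(O[Si](C)(C)C(C)(C)C)c(C2OCCO2)cc1O[Si](C)(C)C(C)(C)C)C(=O)CC[C@H](Br)C(C)(C)/C=C/CO[Si](CC)(CC)CC | intermediate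
17 | methyl (2E,6S,8E)-2-(Ar*-methyl)-6-bromo-7,7-dimethyl-3-(4-methylbenzenesulfonyloxy)-10-(triethylsilyloxy)deca-2,8-dienoate | COC(=O)/C(Cc1cc(O[Si](C)(C)C(C)(C)C)c(C2OCCO2)cc1O[Si](C)(C)C(C)(C)C)=C(/OS(=O)(=O)c1ccc(C)cc1)CC[C@H](Br)C(C)(C)/C=C/CO[Si](CC)(CC)CC | intermediate
18 | methyl (2Z,6S,8E)-2-(Ar*-methyl)-6-bromo-3,7,7-trimethyl-10-(triethylsilyloxy)deca-2,8-dienoate | COC(=O)/C(Cc1cc(O[Si](C)(C)C(C)(C)C)c(C2OCCO2)cc1O[Si](C)(C)C(C)(C)C)=C(/C)CC[C@H](Br)C(C)(C)/C=C/CO[Si](CC)(CC)CC | intermediate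
19 | (3Z,7S,9E)-3-(Ar*-methyl)-7-bromo-4,8,8-trimethyl-11-(triethylsilyloxy)-1-(trimethylsilyl)-2-[(trimethylsilyl)methyl]undeca-3,9-dien-2-ol (not isolated) | C[Si](C)(C)CC(O)(C[Si](C)(C)C)/C(Cc1cc(O[Si](C)(C)C(C)(C)C)c(C2OCCO2)cc1O[Si](C)(C)C(C)(C)C)=C(/C)CC[C@H](Br)C(C)(C)/C=C/CO[Si](CC)(CC)CC | intermediate
20 | triethyl{[(2E,5S,8Z)-9-(Ar*-methyl)-5-bromo-4,4,8-trimethyl-10-[(trimethylsilyl)methyl]undeca-2,8,10-trien-1-yl]oxy}silane | C=C(C[Si](C)(C)C)/C(Cc1cc(O[Si](C)(C)C(C)(C)C)c(C2OCCO2)cc1O[Si](C)(C)C(C)(C)C)=C(/C)CC[C@H](Br)C(C)(C)/C=C/CO[Si](CC)(CC)CC | intermediate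
21 | (2E,5S,8Z)-9-(Ar*-methyl)-5-bromo-4,4,8-trimethyl-10-[(trimethylsilyl)methyl]undeca-2,8,10-trienal (not isolated) | C=C(C[Si](C)(C)C)/C(Cc1cc(O[Si](C)(C)C(C)(C)C)c(C2OCCO2)cc1O[Si](C)(C)C(C)(C)C)=C(/C)CC[C@H](Br)C(C)(C)/C=C/C=O | intermediate
22 | (3S,5S,6R,10S)-9-(Ar*-methyl)-3-bromo-4,4,10-trimethyl-8-[(trimethylsilyl)methyl]-cis-octal-8-ene-6-carbaldehyde (drimane numbering) | C[Si](C)(C)CC=1C[C@@H](C=O)[C@@H]2C(C)(C)[C@@H](Br)CC[C@]2(C)C=1Cc1cc(O[Si](C)(C)C(C)(C)C)c(C2OCCO2)cc1O[Si](C)(C)C(C)(C)C | intermediate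
23 | (3S,5S,10S)-9-(Ar*-methyl)-3-bromo-4,4,10-trimethyl-8-[(trimethylsilyl)methyl]-cis-octal-8-ene (drimane numbering) | C[Si](C)(C)CC=1CC[C@@H]2C(C)(C)[C@@H](Br)CC[C@]2(C)C=1Cc1cc(O[Si](C)(C)C(C)(C)C)c(C2OCCO2)cc1O[Si](C)(C)C(C)(C)C | intermediate
24 | 2-[4-{[(1R,4aS,6S,8aR)-6-bromo-5,5,8a-trimethyl-2-methylidenedecahydronaphthalen-1-yl]methyl}-2,5-bis(tert-butyldimethylsilyloxy)phenyl]-1,3-dioxolane (not isolated) | C=C1CC[C@@H]2C(C)(C)[C@@H](Br)CC[C@]2(C)[C@@H]1Cc1cc(O[Si](C)(C)C(C)(C)C)c(C2OCCO2)cc1O[Si](C)(C)C(C)(C)C | intermediate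
25 | 4-{[(1R,4aS,6S,8aR)-6-bromo-5,5,8a-trimethyl-2-methylidenedecahydronaphthalen-1-yl]methyl}-2,5-bis(tert-butyldimethylsilyloxy)benzaldehyde | C=C1CC[C@@H]2C(C)(C)[C@@H](Br)CC[C@]2(C)[C@@H]1Cc1cc(O[Si](C)(C)C(C)(C)C)c(C=O)cc1O[Si](C)(C)C(C)(C)C | intermediate
26 | 4-{[(1R,4aS,6S,8aR)-6-bromo-5,5,8a-trimethyl-2-methylidenedecahydronaphthalen-1-yl]methyl}-2,5-dihydroxybenzaldehyde | C=C1CC[C@@H]2C(C)(C)[C@@H](Br)CC[C@]2(C)[C@@H]1Cc1cc(O)c(C=O)cc1O | target

**Totals.** Total step count: 16. Longest linear sequence: 12 steps (steps 1 to 4 and 9 to 16; the aryl branch, steps 5 to 8 and 9 to 16, is of equal length).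

**Steps most likely to fail**

Step 13 (cycloaddition). The bond between the neopentylic enal carbon C5 and the fully substituted diene terminus C10 may form so slowly at 110 °C that [1,5]-hydrogen migration from C1 to C7 of the Z-diene, or oligomerisation of the enal, consumes the trienal; the facial bias from C3 may also erode at high temperature. The fallback changes the activation from heat to covalent iminium catalysis. Trienal 21 is isolated after the IBX oxidation and treated with pyrrolidinium trifluoroacetate (20 mol%) in MeCN/H2O at 0 to 23 °C. This forms the α,β-unsaturated iminium salt F1 (not isolated; conjugate addition of the amine is blocked by the neopentylic β-carbon), which should cyclise well below the temperature of the hydrogen shift; hydrolysis of the product iminium returns the route at cycloadduct 22. A chiral imidazolidinone salt can replace pyrrolidine if reagent control is needed on top of the substrate bias.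

Step 12 (allylsilane formation). The second addition of the bulky organocerium reagent to the twisted, doubly flanked carbonyl may stall at the ketone stage through enolisation, or the silica treatment may protodesilylate the diene. The fallback sets out from enoate 18. A single addition of Me3SiCH2Li (2.2 equiv, THF, −78 to 0 °C, NH4Cl quench) gives the α-silyl ketone F2, which is protected as its enolate until work-up. Carbonyl methylenation with Cp2TiMe2 (toluene, 70 °C) then gives diene 20 without any acidic elimination step.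

Step 9 (fragment union). SN2 displacement at the β-branched carbon by the delocalised dianion may be slower than E2 loss of triflic acid, and proton transfer during the one-flask benzylation may give dialkylated material. The fallback sets out from triflate 7 and uses the small, more nucleophilic LiCH2CN (THF, −78 °C) to give the nitrile F3. A Blaise reaction (Zn, BrCH2CO2Me, THF, reflux) converts it to the enamino ester F4, and mild aqueous citric acid gives the β-keto ester F5. Separate benzylation with 12 (K2CO3, acetone) returns the route at 16.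

Further compounds
F1 | step 13 | 1-[(2E,5S,8Z)-9-(Ar*-methyl)-5-bromo-4,4,8-trimethyl-10-[(trimethylsilyl)methyl]undeca-2,8,10-trien-1-ylidene]pyrrolidin-1-ium trifluoroacetate | C=C(C[Si](C)(C)C)/C(Cc1cc(O[Si](C)(C)C(C)(C)C)c(C2OCCO2)cc1O[Si](C)(C)C(C)(C)C)=C(/C)CC[C@H](Br)C(C)(C)/C=C/C=[N+]1CCCC1.[O-]C(=O)C(F)(F)F
F2 | step 12 | (3Z,7S,9E)-3-(Ar*-methyl)-7-bromo-4,8,8-trimethyl-11-(triethylsilyloxy)-1-(trimethylsilyl)undeca-3,9-dien-2-one | C[Si](C)(C)CC(=O)/C(Cc1cc(O[Si](C)(C)C(C)(C)C)c(C2OCCO2)cc1O[Si](C)(C)C(C)(C)C)=C(/C)CC[C@H](Br)C(C)(C)/C=C/CO[Si](CC)(CC)CC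
F3 | step 9 | (4S,6E)-4-bromo-5,5-dimethyl-8-(triethylsilyloxy)oct-6-enenitrile | N#CCC[C@H](Br)C(C)(C)/C=C/CO[Si](CC)(CC)CC
F4 | step 9 | methyl (2Z,6S,8E)-3-amino-6-bromo-7,7-dimethyl-10-(triethylsilyloxy)deca-2,8-dienoate | COC(=O)/C=C(\N)CC[C@H](Br)C(C)(C)/C=C/CO[Si](CC)(CC)CC
F5 | step 9 | methyl (6S,8E)-6-bromo-7,7-dimethyl-3-oxo-10-(triethylsilyloxy)dec-8-enoate | COC(=O)CC(=O)CC[C@H](Br)C(C)(C)/C=C/CO[Si](CC)(CC)CC
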